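## Structural features

CNP0309304.1 is a germacranolide: a ten-membered carbocycle (C1–C10, germacrane numbering) with two E trisubstituted alkenes, C1=C10 and C4=C5, fused along C6–C7 to an α,β-unsaturated γ-lactone (ring O–C6, C7=C11, C12=O). C11 carries an acetoxymethyl group (C13), C2 an acetate and C8 a methacrylate, so three oxygens must end with two different acyl groups in a fixed pattern. There are three stereocentres: C6 (R) and C8 (S) flank the tetrasubstituted C7 with their oxygens cis on the ring, whereas C2 (R) is insulated from both by the two alkenes and cannot be set by relay. The fragile points are four: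
- the C6–H bond, γ to the lactone carbonyl and allylic to C4=C5, hence acidic and epimerisable through a 2-oxyfuran;
- the C13 acetate on the α-carbon of the unsaturated lactone, open to SN2′ displacement;
- the allylic C2 acetate, ionisable by zerovalent palladium or acid;
- the methacrylate, a Michael acceptor.

The real difficulty is closing a ten-membered ring that holds two E alkenes under conditions that spare these groups, above all the C6 centre. The structure offers a way round: the lactone ring O–C6–C7–C11–C12 is a 2,3,4-trisubstituted furan at a higher oxidation level, with C12–H as its only ring hydrogen, and C6 is bonded to the vinyl carbon C5. The C5–C6 bond can therefore be made as a furyl–vinyl sp2–sp2 bond on a flat, non-stereogenic, non-acidic furan, and C6 is created only afterwards.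

## Logic of the disconnections

32 ⇒ 31 ⇒ 30. The C8–O acyl bond is cut, then the hydroxyl is masked as a silyl ether. The methacrylate would not survive hydride, organomagnesium or palladium chemistry, so it goes on last; as a silyl ether the C8 oxygen is also distinct from the two acetate oxygens. The gain is a substrate with only robust esters. The forward steps must free and acylate a hindered secondary alcohol without touching lactone, acetates or C6–H.

30 ⇒ 27 ⇒ 25. The C6–H bond and the C12 carbonyl oxygen are removed: 30 is the reduction product of hemiketal 27, which is the oxygenation product of furan 25. This removes C6 from the list of stereocentres, together with its acidity and the SN2′ activation of the C13 acetate. The single furan hydrogen (C12–H) fixes where the carbonyl will appear. The demand is twofold: singlet oxygen must choose the furan over two trisubstituted alkenes, and hydride must choose one face of the C6 ketone.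

25 ⇒ 24. The C5–C6 bond is cut (key disconnection). It is the only ring bond between a furan α-carbon and a vinyl carbon, so its formation creates no stereocentre and uses two handles that nothing else in the molecule resembles. The gain is the largest in the plan: the ring opens to an acyclic chain carrying C2, C8 and both alkene geometries. The forward step must beat oligomerisation in closing a strained ring and must leave the allylic acetate alone.

24 ⇒ 22 ⇒ 21 ⇒ 20. The C6–Sn bond is traced back to a C6–I bond, the two acetyl groups are removed and the C13 oxygen returns to a silyl ether. A 2-furylstannane is cleaved by iodine and acid, so it cannot be present when the C5 iodide is made. A lithiation at C6 is impossible once that iodide exists. An iodide at C6 survives every earlier step and can be exchanged for magnesium beside the alkenyl iodide, so tin is placed last. The demand is chemoselectivity twice: furyl against alkenyl iodide (with acetates present), and primary against secondary silyl ether.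

20 ⇒ 18. The C4–CH3 and C5–I bonds are cut, leaving a terminal alkyne. Carbometallation builds the E trisubstituted iodoalkene with full geometric control from the simplest precursor. The forward step must accept a free allylic alcohol, two silyl ethers and an iodofuran beside Me3Al.

18 ⇒ 15 + 16. The C2–C3 bond is cut next to the C2 carbinol. C2 has no neighbouring stereocentre to steer it, so it must come from an enantioselective addition to an aldehyde; a propargyl unit brings C3–C5 with the alkyne needed above. The demand is 1,2-addition to an enal under catalyst control that ignores the distant C8 centre.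

15 ⇒ 14 ⇒ 13 ⇒ 12 ⇒ 8 + 10. After adjusting the oxidation level at C2 and removing the silyl group, the C8–C9 bond is cut. A vinylogous aldol addition makes the C8 carbinol and delivers C9, C10 with its methyl, the E C1=C10 alkene and C2 in one bond formation. The chain is thereby separated from the heteroarene. The demand is γ-regioselectivity, E geometry and face selectivity at an aldehyde with two ortho substituents.

8 ⇒ 4 ⇒ 3 ⇒ 2 ⇒ 1. The C6–I bond is cut, then aldehyde and silyl ether are traced to a symmetrical diol and diester. Iodination is possible this early because the aldehyde, masked in situ, directs metalation to its own side of the ring. The demand is regioselectivity between the two furan α-positions and monofunctionalisation of a symmetrical diol.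

10 ⇒ 9. The O–Si bond is cut; the donor is the silyl dienolate of the commercial ester.

## Other disconnections considered

Alternative 1: The cut is C8–C9, on a molecule that already holds the finished butenolide.
- Forward step: the open-chain nitro compound A1 has C8 as a nitromethyl group on C7 and a trans C1–C2 epoxide bearing the C10 isopropenyl unit. Pd2(dba)3 with P(OiPr)3 would ionise the vinyl epoxide to a π-allyl complex over C1–C10–C9 with the C2 oxygen as internal alkoxide. This base forms the C8 nitronate, which attacks C9 and closes the ring to A2.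
- In favour: the ring closes at an sp3 carbon under neutral conditions with the metal as template, and the step unveils the C2 hydroxyl and the E C1=C10 alkene at once. For a ten-membered ring this closure is mechanistically the more forgiving, and on that point it is the better plan. It needs no late redox change on the lactone, which is at least the equal of the chosen endgame.
- Against: C6–H is present when the alkoxide forms and is about as acidic as the nitro compound, so C6 can epimerise through the 2-oxyfuran. The C8 carbanion is also the γ-carbanion of the butenolide and may alkylate through C11. C8 is made without control and must be reset by a Nef reaction and a second substrate-controlled ketone reduction.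
- Comparison: structurally it carries the most fragile centre through the ring closure, where the chosen plan carries none. Mechanistically both are known reaction types stretched to a ten-membered ring. In step count the Nef, reduction and acylation tail makes it longer after ring closure, and A1 is no shorter to make than 24.

Alternative 2: The cut removes C6–C7, C11–C12 and C12–O together, so lactone and carbocycle vanish in one move.
- Forward step: the linear ynal A3 (C6 enal, C7≡C11 alkyne carrying the C13 acetoxymethyl group) would be treated with Mo(CO)3(DMF)3. Zerovalent molybdenum couples alkyne and aldehyde carbonyl to an oxametallacycle, CO inserts, and reductive elimination gives A4, which is identical with 30.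
- In favour: three bonds and two rings in one step, no furan, no tin, no late oxidation or reduction, and a precursor built by the same aldol and propargylation chemistry as the chosen chain. On paper its step economy is clearly the better.
- Against: the hetero-Pauson–Khand reaction is established where the tether closes a five- or six-membered ring. A ten-membered tether gives the two π-systems no proximity, so the oxidative cyclisation is in effect intermolecular. Zerovalent molybdenum also ionises allylic and propargylic esters, and A3 has one of each (C2 and C13). The enal can bind as a heterodiene. C6 is created with only the adjacent C8 centre to bias it.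
- Comparison: structurally it is the more direct. Mechanistically it lies outside the proven range, where the Stille closure lies at its edge. Both plans set C6 under substrate control, which is a draw. The saving of several steps would be real only if the key step worked.

Alternative 3: The ten-membered ring is traced to a six-membered one: C2–C3 is cut and C5–C10 is formed.
- Forward step: the precursor is the furan-fused divinylcyclohexanol A5 (tertiary C5 carbinol with an isopropenyl group, quaternary C10 with methyl and an E silyloxyvinyl group, the two alkenyl groups trans). KH with 18-crown-6 gives the C5 alkoxide, the [3,3] shift through a chair expands ring B by four atoms, and PhNTf2 traps the C4=C5 enolate as the triflate A6.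
- In favour: the ring forms by a unimolecular ring expansion without high dilution, and the chair transfers the configuration of C5 and C10 into both E alkenes and into C2. For making the medium ring itself this is the better method, better also than the chosen macrocyclisation. The furan is used exactly as in the chosen plan, so the two are equal in how they handle the lactone and C6.
- Against: A5 has two contiguous fully substituted stereocentres and a geometrically defined silyl enol ether on a tetrahydrobenzofuran, a much longer synthesis than the chain of 24. The furylic tertiary alkoxide can fragment instead of rearranging. The triflate must then be removed by reduction. Three oxygens under three protecting groups must be unmasked one by one, one of them oxidatively beside a vinylfuran.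
- Comparison: structurally it pays for an easy ring formation with a hard precursor. Mechanistically it is the more secure at the key step. In step economy it is clearly the longer.

Key step: step 15

Abbreviation: TBS = tert-butyl(dimethyl)silyl; positions are given in germacrane numbering.

Assumption: in steps 6 and 10 the catalyst antipode is named after the aldehyde face it has to open (Si at C8, Re at C2); if induction on these substrates runs the other way, the mirror-image catalyst is used with nothing else changed.

## Route

Step 1
Reactants: 1 dimethyl furan-3,4-dicarboxylate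
Product: 2 furan-3,4-diyldimethanol
Conditions: LiAlH4, THF, 0 °C → rt
Reagents that add atoms: none
Why: Ester reduction by LiAlH4 (hydride addition–elimination); the furan is inert and the symmetrical diol is the entry to desymmetrisation.

Step 2
Reactants: 2 furan-3,4-diyldimethanol
Product: 3 [4-(TBS-oxymethyl)furan-3-yl]methanol
Conditions: NaH (1.0 equiv), THF, rt; TBSCl (1.0 equiv)
Reagents that add atoms: tert-butyl(dimethyl)silyl chloride, CC(C)(C)[Si](C)(C)Cl
Why: Monosilylation of a symmetrical diol through its sparingly soluble monosodium alkoxide (O-silylation), which reacts once, so the mono ether should dominate; diol and bis-ether can be recycled.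

Step 3
Reactants: 3 [4-(TBS-oxymethyl)furan-3-yl]methanol
Product: 4 4-(TBS-oxymethyl)furan-3-carbaldehyde
Conditions: MnO2, CH2Cl2, rt
Reagents that add atoms: none
Why: MnO2 oxidation of a heteroaryl carbinol (benzylic-type alcohol) stops at the aldehyde and leaves silyl ether and furan alone.

Step 4
Reactants: 4 4-(TBS-oxymethyl)furan-3-carbaldehyde
Product: 8 4-(TBS-oxymethyl)-2-iodofuran-3-carbaldehyde, via lithium amino alkoxide 5 (not isolated), via C6-lithiated amino alkoxide 6 (not isolated), via C6-iodinated amino alkoxide 7 (not isolated)
Conditions: LiN(Me)CH2CH2NMe2 (from the amine and n-BuLi), THF, −78 → −20 °C; n-BuLi, −20 °C; I2, THF, −78 °C; H2O, aq Na2S2O3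
Reagents that add atoms: iodine, II
Why: α-Amino alkoxide directed ortho-lithiation: the lithium amide masks the aldehyde as a hemiaminal alkoxide whose diamine arm chelates n-BuLi and places it at C6, whereas C12 has only the bulky, non-coordinating silyloxymethyl neighbour; iodine traps the furyllithium and water returns the aldehyde. The C6 handle is installed as iodide because a stannane could not be carried through the acid, Me3Al and I2 of later steps.

Step 5
Reactants: 9 methyl 3-methylbut-2-enoate
Product: 10 tert-butyl[(1-methoxy-3-methylbuta-1,3-dien-1-yl)oxy]dimethylsilane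
Conditions: LiN(iPr)2, THF, −78 °C; TBSCl, DMPU, −78 °C → rt
Reagents that add atoms: tert-butyl(dimethyl)silyl chloride, CC(C)(C)[Si](C)(C)Cl
Why: γ-Deprotonation of the enoate and O-silylation (silyl ketene acetal formation) give the vinylogous donor; the ketene acetal geometry is irrelevant because that carbon becomes the ester carbonyl again.

Step 6
Reactants: 8 4-(TBS-oxymethyl)-2-iodofuran-3-carbaldehyde; 10 tert-butyl[(1-methoxy-3-methylbuta-1,3-dien-1-yl)oxy]dimethylsilane
Product: 12 methyl (2E,5S)-5-[4-(TBS-oxymethyl)-2-iodofuran-3-yl]-5-hydroxy-3-methylpent-2-enoate, via trichlorosilyl aldolate 11 (not isolated)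
Conditions: SiCl4 (1.1 equiv), (S,S)-bisphosphoramide (binaphthyldiamine-derived, 5 mol%), iPr2NEt (10 mol%), CH2Cl2, −78 °C; aq NaHCO3
Reagents that add atoms: none
Why: Catalytic enantioselective vinylogous Mukaiyama aldol under Lewis-base activation of SiCl4: the phosphoramide-bound chlorosilyl cation activates the aldehyde and the dienolate attacks through its unhindered γ-CH2 in an open transition state, giving the E enoate (any Z isomer would lactonise and be removed). C8 is set as S by attack on the Si face of the formyl group under catalyst control alone.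

Step 7
Reactants: 12 methyl (2E,5S)-5-[4-(TBS-oxymethyl)-2-iodofuran-3-yl]-5-hydroxy-3-methylpent-2-enoate
Product: 13 methyl (2E,5S)-5-(TBS-oxy)-5-[4-(TBS-oxymethyl)-2-iodofuran-3-yl]-3-methylpent-2-enoate
Conditions: TBSOTf, 2,6-lutidine, CH2Cl2, −78 → 0 °C
Reagents that add atoms: tert-butyl(dimethyl)silyl trifluoromethanesulfonate, CC(C)(C)[Si](C)(C)OS(=O)(=O)C(F)(F)F
Why: O-Silylation of the hindered furyl carbinol with the silyl triflate; it masks the C8 oxygen with a group distinct from the later acetates.

Step 8
Reactants: 13 methyl (2E,5S)-5-(TBS-oxy)-5-[4-(TBS-oxymethyl)-2-iodofuran-3-yl]-3-methylpent-2-enoate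
Product: 14 (2E,5S)-5-(TBS-oxy)-5-[4-(TBS-oxymethyl)-2-iodofuran-3-yl]-3-methylpent-2-en-1-ol
Conditions: iBu2AlH (2.2 equiv), CH2Cl2, −78 °C; aq potassium sodium tartrate
Reagents that add atoms: none
Why: 1,2-Reduction of the α,β-unsaturated ester to the allylic alcohol at low temperature; iodofuran, silyl ethers and the E alkene are untouched.

Step 9
Reactants: 14 (2E,5S)-5-(TBS-oxy)-5-[4-(TBS-oxymethyl)-2-iodofuran-3-yl]-3-methylpent-2-en-1-ol
Product: 15 (2E,5S)-5-(TBS-oxy)-5-[4-(TBS-oxymethyl)-2-iodofuran-3-yl]-3-methylpent-2-enal
Conditions: MnO2, CH2Cl2, rt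
Reagents that add atoms: none
Why: Allylic oxidation with MnO2 gives the E enal without over-oxidation or alkene isomerisation.

Step 10
Reactants: 15 (2E,5S)-5-(TBS-oxy)-5-[4-(TBS-oxymethyl)-2-iodofuran-3-yl]-3-methylpent-2-enal; 16 4,4,5,5-tetramethyl-2-(propa-1,2-dien-1-yl)-1,3,2-dioxaborolane
Product: 18 (4R,5E,8S)-8-(TBS-oxy)-8-[4-(TBS-oxymethyl)-2-iodofuran-3-yl]-6-methyloct-5-en-1-yn-4-ol, via pinacol boronate ester 17 (not isolated)
Conditions: (R)-TRIP (3,3′-bis(2,4,6-triisopropylphenyl)binaphthyl hydrogen phosphate, 10 mol%), 4 Å MS, toluene, −20 °C; aq NaHCO3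
Reagents that add atoms: none
Why: Chiral phosphoric acid catalysed propargylation of an aldehyde with an allenylboronate (SE2′ through a six-membered chair): the acid bridges the boronate oxygen and the formyl group and exposes the Re face, which sets C2 as R independently of the remote C8 centre. The cyclic transition state allows only 1,2-addition to the enal.

Step 11
Reactants: 18 (4R,5E,8S)-8-(TBS-oxy)-8-[4-(TBS-oxymethyl)-2-iodofuran-3-yl]-6-methyloct-5-en-1-yn-4-ol
Product: 20 (1E,4R,5E,8S)-8-(TBS-oxy)-8-[4-(TBS-oxymethyl)-2-iodofuran-3-yl]-1-iodo-2,6-dimethylocta-1,5-dien-4-ol, via alkenylalane 19 (not isolated)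
Conditions: Me3Al (3.5 equiv), Cp2ZrCl2 (0.5 equiv), CH2Cl2, 0 °C → rt; I2, THF, −30 °C; aq potassium sodium tartrate
Reagents that add atoms: trimethylaluminium, C[Al](C)C; iodine, II
Why: Negishi carboalumination: Zr-catalysed syn addition of Me–Al across the terminal alkyne puts methyl on C4 and aluminium on C5, and iodinolysis with retention gives the E vinyl iodide; the alcohol is carried as its aluminium alkoxide and the iodofuran does not react. No tin is present at this stage, so iodine can be used freely.

Step 12
Reactants: 20 (1E,4R,5E,8S)-8-(TBS-oxy)-8-[4-(TBS-oxymethyl)-2-iodofuran-3-yl]-1-iodo-2,6-dimethylocta-1,5-dien-4-ol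
Product: 21 (1E,4R,5E,8S)-8-(TBS-oxy)-8-[4-(hydroxymethyl)-2-iodofuran-3-yl]-1-iodo-2,6-dimethylocta-1,5-dien-4-ol
Conditions: HF·pyridine, pyridine, THF, 0 °C
Reagents that add atoms: none
Why: Selective desilylation: buffered HF·pyridine cleaves the unhindered primary silyl ether at C13 much faster than the secondary one at C8, which is flanked by the iodofuran.

Step 13
Reactants: 21 (1E,4R,5E,8S)-8-(TBS-oxy)-8-[4-(hydroxymethyl)-2-iodofuran-3-yl]-1-iodo-2,6-dimethylocta-1,5-dien-4-ol
Product: 22 (1E,4R,5E,8S)-8-[4-(acetoxymethyl)-2-iodofuran-3-yl]-8-(TBS-oxy)-1-iodo-2,6-dimethylocta-1,5-dien-4-yl acetate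
Conditions: Ac2O, pyridine, DMAP (cat.), CH2Cl2, 0 °C → rt
Reagents that add atoms: acetic anhydride, CC(=O)OC(C)=O
Why: DMAP-catalysed acetylation of the primary C13 and the secondary allylic C2 alcohol in one operation.

Step 14
Reactants: 22 (1E,4R,5E,8S)-8-[4-(acetoxymethyl)-2-iodofuran-3-yl]-8-(TBS-oxy)-1-iodo-2,6-dimethylocta-1,5-dien-4-yl acetate
Product: 24 (1E,4R,5E,8S)-8-[4-(acetoxymethyl)-2-(tributylstannyl)furan-3-yl]-8-(TBS-oxy)-1-iodo-2,6-dimethylocta-1,5-dien-4-yl acetate, via furylmagnesium chloride 23 (not isolated)
Conditions: iPrMgCl·LiCl (1.05 equiv), THF, −40 °C; Bu3SnCl, −40 → 0 °C; Et3N-deactivated silica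
Reagents that add atoms: tributyltin chloride, CCCC[Sn](Cl)(CCCC)CCCC
Why: Iodine–magnesium exchange then transmetallation to tin: the 2-iodofuran should exchange far faster than the unactivated alkenyl iodide because the furyl carbanion is stabilised by the adjacent ring oxygen, and at −40 °C the hindered reagent should spare the acetates. The acid- and iodine-sensitive stannane is thus made only in the last operation before ring closure.

Step 15
Reactants: 24 (1E,4R,5E,8S)-8-[4-(acetoxymethyl)-2-(tributylstannyl)furan-3-yl]-8-(TBS-oxy)-1-iodo-2,6-dimethylocta-1,5-dien-4-yl acetate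
Product: 25 ten-membered furanophane (furan O–C6=C7–C11=C12 fused at C6–C7; 2R,8S; 1(10)E,4E; 2-OAc, 13-OAc, 8-OTBS)
Conditions: Pd2(dba)3 (10 mol%), AsPh3 (80 mol%), iPr2NEt (2 equiv), degassed DMF–THF (1:1), 0.001 M by syringe pump, 40 °C
Reagents that add atoms: none
Why: Intramolecular Stille coupling; the closest known reaction type is the macrocyclisation of 2-furyl- and alkenylstannanes with vinyl iodides. Zerovalent palladium inserts into the C5–I bond with retention of the E geometry, the electron-rich 2-furylstannane transmetallates (the slow step, helped by the weakly bound AsPh3), and reductive elimination from the eleven-membered diorganopalladium ring forms C5–C6. The ten-membered ring is closed end to end between two sp2 carbons, so closure depends on the reach of the chain and not on an attack trajectory. No stereocentre is formed: C2 and C8 are spectators, and the flat furan keeps C6 non-stereogenic and non-acidic. The step needs ring closure to win over oligomerisation; this is served by slow addition at millimolar concentration, by the two E alkenes and the furan, which leave only six rotatable bonds between the termini, and by the C8 silyloxy branch beside the furan, which turns the chain back towards C6. Retention of alkene geometry follows from the mechanism. The C2 allylic and C13 furylmethyl acetates should not be ionised by the arsine-ligated catalyst at 40 °C, and iPr2NEt guards the stannane against protodestannylation.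

Step 16
Reactants: 25 ten-membered furanophane
Product: 27 C6 hydroxybutenolide (6-hydroxy-6,12-olide with C7=C11; C6 epimers; otherwise as 25), via furan endoperoxide 26 (not isolated)
Conditions: O2, visible light, tetraphenylporphyrin (cat.), iPr2NEt, CH2Cl2, −78 °C
Reagents that add atoms: dioxygen, O=O
Why: [4+2] Cycloaddition of singlet oxygen across C6 and C12 followed by base-induced Kornblum–DeLaMare fragmentation: the amine removes the only endoperoxide hydrogen (on C12), so the carbonyl appears at C12 and the hydroxyl at C6 without regiochemical ambiguity. The trisubstituted furan should react far faster than the two trisubstituted alkenes at −78 °C; C6 forms as an inconsequential hemiketal mixture.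

Step 17
Reactants: 27 C6 hydroxybutenolide
Product: 30 (2R,6R,8S)-2,13-diacetoxy-8-(TBS-oxy)germacra-1(10)E,4E,7(11)-trien-6,12-olide, via sodium keto carboxylate 28 (not isolated), via sodium hydroxy carboxylate 29 (not isolated)
Conditions: NaBH4, CeCl3·7H2O, MeOH–THF, −40 → 0 °C; 1 M HCl to pH 3
Reagents that add atoms: none
Why: Luche-type 1,2-reduction: borohydride opens the pseudo-acid to the keto carboxylate and reduces the cross-conjugated C6 ketone, and acidification closes the γ-lactone; acetates survive at low temperature. C6 is set by hydride attack on the outer face of the ketone, which is twisted out of the C7=C11 plane with its inner face turned into the ring; the conformer with C5 and the C8 silyloxy group on opposite sides of that plane leads to 6R (C6–O cis to C8–O). This is the least secure stereocentre of the route.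

Step 18
Reactants: 30 (2R,6R,8S)-2,13-diacetoxy-8-(TBS-oxy)germacra-1(10)E,4E,7(11)-trien-6,12-olide
Product: 31 (2R,6R,8S)-2,13-diacetoxy-8-hydroxygermacra-1(10)E,4E,7(11)-trien-6,12-olide
Conditions: HF·pyridine, THF, 0 °C → rt
Reagents that add atoms: none
Why: Desilylation under mildly acidic, non-basic conditions frees the C8 alcohol without touching lactone, acetates or the base-sensitive C6–H; lactone migration to O8 is impossible because C8 lies trans to C12 across C7=C11.

Step 19
Reactants: 31 (2R,6R,8S)-2,13-diacetoxy-8-hydroxygermacra-1(10)E,4E,7(11)-trien-6,12-olide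
Product: 32 (2R,6R,8S)-2,13-diacetoxy-8-(methacryloyloxy)germacra-1(10)E,4E,7(11)-trien-6,12-olide (CNP0309304.1)
Conditions: methacrylic anhydride, Et3N, DMAP (cat.), BHT (trace), CH2Cl2, 0 °C
Reagents that add atoms: methacrylic anhydride, C=C(C)C(=O)OC(=O)C(C)=C
Why: DMAP-catalysed acylation of the secondary alcohol with the anhydride; the amine bases are too weak to deprotonate C6, and the radical inhibitor prevents polymerisation.

## Compound list

1 | dimethyl furan-3,4-dicarboxylate | COC(=O)c1cocc1C(=O)OC | starting material
2 | furan-3,4-diyldimethanol | OCc1cocc1CO | intermediate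
3 | [4-(TBS-oxymethyl)furan-3-yl]methanol | CC(C)(C)[Si](C)(C)OCc1cocc1CO | intermediate
4 | 4-(TBS-oxymethyl)furan-3-carbaldehyde | CC(C)(C)[Si](C)(C)OCc1cocc1C=O | intermediate
5 | lithium α-amino alkoxide from 4 and lithium N,N,N′-trimethylethylenediamide (racemic at the hemiaminal carbon) | CC(C)(C)[Si](C)(C)OCc1cocc1C([O-])N(C)CCN(C)C.[Li+] | intermediate (not isolated)
6 | C6-lithiated α-amino alkoxide | CC(C)(C)[Si](C)(C)OCc1coc([Li])c1C([O-])N(C)CCN(C)C.[Li+] | intermediate (not isolated)
7 | C6-iodinated α-amino alkoxide | CC(C)(C)[Si](C)(C)OCc1coc(I)c1C([O-])N(C)CCN(C)C.[Li+] | intermediate (not isolated)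
8 | 4-(TBS-oxymethyl)-2-iodofuran-3-carbaldehyde | CC(C)(C)[Si](C)(C)OCc1coc(I)c1C=O | intermediate
9 | methyl 3-methylbut-2-enoate | COC(=O)C=C(C)C | starting material
10 | tert-butyl[(1-methoxy-3-methylbuta-1,3-dien-1-yl)oxy]dimethylsilane (ketene acetal geometry undefined and lost in step 6) | C=C(C)C=C(OC)O[Si](C)(C)C(C)(C)C | intermediate
11 | trichlorosilyl ether of 12 (5S) | COC(=O)/C=C(C)/C[C@H](O[Si](Cl)(Cl)Cl)c1c(I)occ1CO[Si](C)(C)C(C)(C)C | intermediate (not isolated)
12 | methyl (2E,5S)-5-[4-(TBS-oxymethyl)-2-iodofuran-3-yl]-5-hydroxy-3-methylpent-2-enoate | COC(=O)/C=C(C)/C[C@H](O)c1c(I)occ1CO[Si](C)(C)C(C)(C)C | intermediate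
13 | methyl (2E,5S)-5-(TBS-oxy)-5-[4-(TBS-oxymethyl)-2-iodofuran-3-yl]-3-methylpent-2-enoate | COC(=O)/C=C(C)/C[C@H](O[Si](C)(C)C(C)(C)C)c1c(I)occ1CO[Si](C)(C)C(C)(C)C | intermediate
14 | (2E,5S)-5-(TBS-oxy)-5-[4-(TBS-oxymethyl)-2-iodofuran-3-yl]-3-methylpent-2-en-1-ol | OC/C=C(C)/C[C@H](O[Si](C)(C)C(C)(C)C)c1c(I)occ1CO[Si](C)(C)C(C)(C)C | intermediate
15 | (2E,5S)-5-(TBS-oxy)-5-[4-(TBS-oxymethyl)-2-iodofuran-3-yl]-3-methylpent-2-enal | O=C/C=C(C)/C[C@H](O[Si](C)(C)C(C)(C)C)c1c(I)occ1CO[Si](C)(C)C(C)(C)C | intermediate
16 | 4,4,5,5-tetramethyl-2-(propa-1,2-dien-1-yl)-1,3,2-dioxaborolane (allenylboronic acid pinacol ester) | C=C=CB1OC(C)(C)C(C)(C)O1 | starting material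
17 | pinacol boronate ester of 18 (4R,8S) | C#CC[C@@H](OB1OC(C)(C)C(C)(C)O1)/C=C(C)/C[C@H](O[Si](C)(C)C(C)(C)C)c1c(I)occ1CO[Si](C)(C)C(C)(C)C | intermediate (not isolated)
18 | (4R,5E,8S)-8-(TBS-oxy)-8-[4-(TBS-oxymethyl)-2-iodofuran-3-yl]-6-methyloct-5-en-1-yn-4-ol | C#CC[C@@H](O)/C=C(C)/C[C@H](O[Si](C)(C)C(C)(C)C)c1c(I)occ1CO[Si](C)(C)C(C)(C)C | intermediate
19 | (E)-C5 dimethylalkenylalane, C2 oxygen as dimethylaluminium alkoxide (2R,8S) | C[Al](C)/C=C(\C)C[C@@H](O[Al](C)C)/C=C(C)/C[C@H](O[Si](C)(C)C(C)(C)C)c1c(I)occ1CO[Si](C)(C)C(C)(C)C | intermediate (not isolated)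
20 | (1E,4R,5E,8S)-8-(TBS-oxy)-8-[4-(TBS-oxymethyl)-2-iodofuran-3-yl]-1-iodo-2,6-dimethylocta-1,5-dien-4-ol | I/C=C(\C)C[C@@H](O)/C=C(C)/C[C@H](O[Si](C)(C)C(C)(C)C)c1c(I)occ1CO[Si](C)(C)C(C)(C)C | intermediate
21 | (1E,4R,5E,8S)-8-(TBS-oxy)-8-[4-(hydroxymethyl)-2-iodofuran-3-yl]-1-iodo-2,6-dimethylocta-1,5-dien-4-ol | I/C=C(\C)C[C@@H](O)/C=C(C)/C[C@H](O[Si](C)(C)C(C)(C)C)c1c(I)occ1CO | intermediate
22 | (1E,4R,5E,8S)-8-[4-(acetoxymethyl)-2-iodofuran-3-yl]-8-(TBS-oxy)-1-iodo-2,6-dimethylocta-1,5-dien-4-yl acetate | I/C=C(\C)C[C@@H](OC(C)=O)/C=C(C)/C[C@H](O[Si](C)(C)C(C)(C)C)c1c(I)occ1COC(C)=O | intermediate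
23 | C6 furylmagnesium chloride of 22 | I/C=C(\C)C[C@@H](OC(C)=O)/C=C(C)/C[C@H](O[Si](C)(C)C(C)(C)C)c1c([Mg]Cl)occ1COC(C)=O | intermediate (not isolated)
24 | (1E,4R,5E,8S)-8-[4-(acetoxymethyl)-2-(tributylstannyl)furan-3-yl]-8-(TBS-oxy)-1-iodo-2,6-dimethylocta-1,5-dien-4-yl acetate | CC(C)(C)[Si](C)(C)O[C@@H](C/C(C)=C/[C@H](OC(C)=O)C/C(C)=C/I)c1c(COC(C)=O)coc1[Sn](CCCC)(CCCC)CCCC | intermediate
25 | ten-membered furanophane (2R,8S; 1(10)E,4E; 2-OAc, 13-OAc, 8-OTBS) | CC(C)(C)[Si](C)(C)O[C@H]1C/C(C)=C/[C@H](OC(C)=O)C/C(C)=C/c2occ(COC(C)=O)c12 | intermediate
26 | furan endoperoxide (O–O across C6 and C12; both facial adducts) | CC(C)(C)[Si](C)(C)O[C@H]1C/C(C)=C/[C@H](OC(C)=O)C/C(C)=C/C23OOC(O2)C(COC(C)=O)=C13 | intermediate (not isolated)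
27 | C6 hydroxybutenolide (C6 epimers) | CC(C)(C)[Si](C)(C)O[C@H]1C/C(C)=C/[C@H](OC(C)=O)C/C(C)=C/C2(O)OC(=O)C(COC(C)=O)=C12 | intermediate
28 | sodium (Z)-keto carboxylate (C6 ketone, C12 carboxylate) | CC(C)(C)[Si](C)(C)O[C@H]1C/C(C)=C/[C@H](OC(C)=O)C/C(C)=C/C(=O)/C1=C(/COC(C)=O)C(=O)[O-].[Na+] | intermediate (not isolated)
29 | sodium (6R)-hydroxy carboxylate | CC(C)(C)[Si](C)(C)O[C@H]1C/C(C)=C/[C@H](OC(C)=O)C/C(C)=C/[C@@H](O)/C1=C(/COC(C)=O)C(=O)[O-].[Na+] | intermediate (not isolated)
30 | (2R,6R,8S)-2,13-diacetoxy-8-(TBS-oxy)germacra-1(10)E,4E,7(11)-trien-6,12-olide | CC(C)(C)[Si](C)(C)O[C@H]1C/C(C)=C/[C@H](OC(C)=O)C/C(C)=C/[C@H]2OC(=O)C(COC(C)=O)=C12 | intermediate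
31 | (2R,6R,8S)-2,13-diacetoxy-8-hydroxygermacra-1(10)E,4E,7(11)-trien-6,12-olide | O[C@H]1C/C(C)=C/[C@H](OC(C)=O)C/C(C)=C/[C@H]2OC(=O)C(COC(C)=O)=C12 | intermediate
32 | (2R,6R,8S)-2,13-diacetoxy-8-(methacryloyloxy)germacra-1(10)E,4E,7(11)-trien-6,12-olide (CNP0309304.1) | C=C(C)C(=O)O[C@H]1C/C(C)=C/[C@H](OC(C)=O)C/C(C)=C/[C@H]2OC(=O)C(COC(C)=O)=C12 | target

## Step count and least certain steps

Total: 19 steps. Longest linear sequence: 18 steps (1 → 32 through steps 1–4 and 6–19); dienolate 10 is a one-step side branch.

Step 15 (key step). Most likely failure: oligomerisation outrunning closure of the strained ring, because reductive elimination needs both termini cis on palladium and a chain of this length can only just reach; slow transmetallation also leaves time for protodestannylation and for ionisation of the C2 acetate. Fallback (C5–C6 made by carbonyl addition instead of cross-coupling, dearomatisation before ring closure): set out from 22. Iodine–magnesium exchange as in step 14 with a methanol quench gives the C6-unsubstituted furan F1. Photooxygenation as in step 16, where the hindered base should remove the more exposed C12–H, gives the hydroxybutenolide F2 with a masked aldehyde at C6. MeI with K2CO3 opens it to the (Z)-formyl methyl ester F3. An intramolecular Nozaki–Hiyama–Kishi reaction (CrCl2, NiCl2 cat., DMSO–THF, high dilution) adds the C5 alkenylchromium to the C6 aldehyde, and the alkoxide closes onto the C12 ester to rejoin the route at 30. The ring then closes at an sp3 carbon, the classical way to germacranolides, in the same number of steps, at the price of a C6 centre formed under substrate control.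

Step 14. Most likely failure: loss of chemoselectivity in the halogen–metal exchange (competing exchange at the alkenyl iodide), attack of organomagnesium species on the acetates, or protodestannylation during isolation. Fallback: from 22, direct insertion of zinc (Zn dust, LiCl, THF, 25 °C) into the furyl C–I bond, which alkenyl iodides and esters should tolerate, gives the furylzinc iodide F4. Without isolation, slow addition to Pd2(dba)3 and 2-dicyclohexylphosphino-2′,6′-dimethoxybiphenyl closes the ring by intramolecular Negishi coupling and rejoins the route at 25, bypassing the stannane.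

Step 17. Most likely failure: poor facial selectivity in hydride addition to the C6 ketone (the face offered depends on which ring conformer reacts), conjugate reduction of the dienone, or SN2′ loss of the C13 acetate once the lactone has closed. Fallback (reagent control instead of substrate control): from 27, TMSCHN2 in MeOH–toluene gives the open-chain methyl keto ester F5. Corey–Bakshi–Shibata reduction with the (S)-methyl oxazaborolidine and catecholborane at −40 °C, with the tetrasubstituted C7 alkene as the large group and the C5 vinyl carbon as the small one, gives the 6R hydroxy ester F6, which lactonises with a trace of acid to 30.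

Step 16. Most likely failure: competing ene reaction of singlet oxygen at C1=C10 or C4=C5, or cycloaddition across the C4=C5–C6=C7 diene, if the furan is slowed by ring strain. Fallback (two-electron oxidant in place of singlet oxygen): from 25, NBS with NaHCO3 in aqueous THF at −20 °C should attack the much more electron-rich furan first and open it to the (Z)-keto enal F7. Pinnick oxidation (NaClO2, NaH2PO4, 2-methylbut-2-ene) of the C12 aldehyde gives the acid, which closes to 27.

Step 6. Most likely failure: low conversion or low facial selectivity at an aldehyde with substituents at both ortho positions, or erosion of γ and E selectivity. Fallback (C8 set by propargylation, the C1=C10 alkene by carbometallation): from 8, allenylboronate 16 with (S)-TRIP (Si-face attack) gives the homopropargylic alcohol F8. TBSOTf with 2,6-lutidine gives its silyl ether F9. Zr-catalysed carboalumination as in step 11 with trapping by methyl chloroformate gives the E enoate 13, where the route is rejoined at the price of one more linear step.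

## Further compounds

F1 | step 15 | (1E,4R,5E,8S)-8-[4-(acetoxymethyl)furan-3-yl]-8-(TBS-oxy)-1-iodo-2,6-dimethylocta-1,5-dien-4-yl acetate | I/C=C(\C)C[C@@H](OC(C)=O)/C=C(C)/C[C@H](O[Si](C)(C)C(C)(C)C)c1cocc1COC(C)=O
F2 | step 15 | open-chain hydroxybutenolide (C6 lactol, C12 carbonyl, C6 epimers) with the C5 vinyl iodide | I/C=C(\C)C[C@@H](OC(C)=O)/C=C(C)/C[C@H](O[Si](C)(C)C(C)(C)C)C1=C(COC(C)=O)C(=O)OC1O
F3 | step 15 | (Z)-formyl methyl ester (C6 aldehyde, C12 methyl ester) with the C5 vinyl iodide | I/C=C(\C)C[C@@H](OC(C)=O)/C=C(C)/C[C@H](O[Si](C)(C)C(C)(C)C)/C(C=O)=C(\COC(C)=O)C(=O)OC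
F4 | step 14 | C6 furylzinc iodide of 22 | I/C=C(\C)C[C@@H](OC(C)=O)/C=C(C)/C[C@H](O[Si](C)(C)C(C)(C)C)c1c([Zn]I)occ1COC(C)=O
F5 | step 17 | macrocyclic methyl (Z)-keto ester (C6 ketone, C12 methyl ester) | CC(C)(C)[Si](C)(C)O[C@H]1C/C(C)=C/[C@H](OC(C)=O)C/C(C)=C/C(=O)/C1=C(/COC(C)=O)C(=O)OC
F6 | step 17 | macrocyclic methyl (6R)-hydroxy ester | CC(C)(C)[Si](C)(C)O[C@H]1C/C(C)=C/[C@H](OC(C)=O)C/C(C)=C/[C@@H](O)/C1=C(/COC(C)=O)C(=O)OC
F7 | step 16 | macrocyclic (Z)-keto enal (C6 ketone, C12 aldehyde) | CC(C)(C)[Si](C)(C)O[C@H]1C/C(C)=C/[C@H](OC(C)=O)C/C(C)=C/C(=O)/C1=C(/COC(C)=O)C=O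
F8 | step 6 | (1S)-1-[4-(TBS-oxymethyl)-2-iodofuran-3-yl]but-3-yn-1-ol | C#CC[C@H](O)c1c(I)occ1CO[Si](C)(C)C(C)(C)C
F9 | step 6 | TBS ether of F8 | C#CC[C@H](O[Si](C)(C)C(C)(C)C)c1c(I)occ1CO[Si](C)(C)C(C)(C)C
A1 | alternative 1 | open-chain butenolide with C8 nitromethyl group and trans C1–C2 vinyl epoxide (6R) | C=C(C)[C@H]1O[C@@H]1C/C(C)=C/[C@H]2OC(=O)C(CO[Si](C)(C)C(C)(C)C)=C2C[N+](=O)[O-]
A2 | alternative 1 | C8-nitro germacranolide with free C2 alcohol (C8 epimers) | O=[N+]([O-])C1C/C(C)=C/[C@H](O)C/C(C)=C/[C@H]2OC(=O)C(CO[Si](C)(C)C(C)(C)C)=C12
A3 | alternative 2 | linear ynal (C6 enal, C7≡C11 alkyne, 2R,8S) | O=C/C=C(\C)C[C@@H](OC(C)=O)/C=C(C)/C[C@H](O[Si](C)(C)C(C)(C)C)C#CCOC(C)=O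
A4 | alternative 2 | bicyclic germacranolide with C8 silyl ether (identical with 30) | CC(C)(C)[Si](C)(C)O[C@H]1C/C(C)=C/[C@H](OC(C)=O)C/C(C)=C/[C@H]2OC(=O)C(COC(C)=O)=C12
A5 | alternative 3 | furan-fused trans-divinylcyclohexanol (C5 S carbinol with isopropenyl; C10 R with methyl and E silyloxyvinyl; C8 S PMB ether) | C=C(C)[C@@]1(O)c2occ(CO[Si](C)(C)C(C)(C)C)c2[C@@H](OCc2ccc(OC)cc2)C[C@]1(C)/C=C/O[Si](C)(C)C(C)(C)C
A6 | alternative 3 | ten-membered furanophane C5 enol triflate | COc1ccc(CO[C@H]2C/C(C)=C/[C@H](O[Si](C)(C)C(C)(C)C)C/C(C)=C(\OS(=O)(=O)C(F)(F)F)c3occ(CO[Si](C)(C)C(C)(C)C)c23)cc1
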